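**Retrosynthetic overview**
1. Target 18 ⇐ debromo phenol 16: both brominations (para and the free ortho position of the phenol) come last.
2. 16 ⇐ tosylhydrazone 13: the derived diazoalkane adds across its own terminal alkene (cyclopentane and pyrazoline rings close together), then N2 loss contracts the pyrazoline to the cyclopropane; both new stereocentres are relayed from the quaternary carbon.
3. 13 ⇐ methyl ketone 11 ⇐ aryl lactone 8: a one-carbon nucleophile opens the lactone and releases the phenol without a protecting group.
4. 8 ⇐ lactone 4 + acrolein: catalytic asymmetric Michael addition sets the quaternary centre, then methylenation.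
5. 4 ⇐ 2-bromo-5-methylphenol + tert-butyl propanoate. Ring order: lactone (temporary), then cyclopentane and pyrazoline together, then cyclopropane; the arene is bought.

Assumption: the sense of induction in step 2 cannot be predicted with certainty; the quinine-derived thiourea is written, and its quinidine-derived pseudoenantiomer, N-[3,5-bis(trifluoromethyl)phenyl]-N′-[(9R)-6′-methoxycinchonan-9-yl]thiourea, is used instead if that is the one delivering (S)-6. Compounds 1, 2, 5, 7, 9, 12 and 17 are commercial.

**Route**

Step 1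
Reactants: 1 2-bromo-5-methylphenol; 2 tert-butyl propanoate
Product: 4 3,6-dimethyl-1-benzofuran-2(3H)-one (racemic), via tert-butyl arylpropanoate 3 (not isolated)
Conditions: LiN(SiMe3)2 (3.5 equiv), Pd(dba)2 (3 mol %), P(tBu)3 (6 mol %), PhMe, rt to 50 °C; then CF3CO2H, 60 °C
Reagents that add atoms: tert-butyl propanoate, CCC(=O)OC(C)(C)C
Why: Palladium-catalysed α-arylation of the ester lithium enolate (Buchwald–Hartwig-type enolate arylation, which accepts o-bromophenoxides and stops at mono-arylation for tert-butyl propanoate), followed by acid-mediated loss of the tert-butyl group and lactonisation of the o-hydroxyaryl acid; C3 is formed racemic and stays enolisable, so it is set only in step 2.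

Step 2
Reactants: 4 3,6-dimethyl-1-benzofuran-2(3H)-one; 5 acrolein
Product: 6 3-[(3S)-3,6-dimethyl-2-oxo-2,3-dihydro-1-benzofuran-3-yl]propanal
Conditions: N-[3,5-bis(trifluoromethyl)phenyl]-N′-[(8α,9S)-6′-methoxycinchonan-9-yl]thiourea (10 mol %), acrolein (2 equiv), CH2Cl2, −40 °C
Reagents that add atoms: acrolein, C=CC=O
Why: Organocatalytic asymmetric Michael addition in which the quinuclidine nitrogen deprotonates the acidic C3–H, the thiourea holds the aromatic enolate in a chiral ion pair and acrolein is hydrogen-bonded, so that attack on one enolate face creates the all-carbon quaternary centre as (S), as in known bifunctional amine–thiourea Michael additions of 3-substituted benzofuranones.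

Step 3
Reactants: 6 3-[(3S)-3,6-dimethyl-2-oxo-2,3-dihydro-1-benzofuran-3-yl]propanal; 7 methyltriphenylphosphonium bromide
Product: 8 (3S)-3-(but-3-en-1-yl)-3,6-dimethyl-1-benzofuran-2(3H)-one
Conditions: Ph3PCH3Br (1.1 equiv), KN(SiMe3)2 (1.05 equiv), THF, −78 to 0 °C
Reagents that add atoms: methyltriphenylphosphonium bromide, C[P+](c1ccccc1)(c1ccccc1)c1ccccc1.[Br-]
Why: Wittig methylenation, in which the ylide at −78 °C reacts with the aldehyde and not with the hindered aryl lactone, and the quaternary centre cannot epimerise.

Step 4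
Reactants: 8 (3S)-3-(but-3-en-1-yl)-3,6-dimethyl-1-benzofuran-2(3H)-one; 9 (trimethylsilyl)methyllithium
Product: 11 (3S)-3-(2-hydroxy-4-methylphenyl)-3-methylhept-6-en-2-one, via silyl ketone 10 (not isolated)
Conditions: Me3SiCH2Li (2.5 equiv), THF, −78 to 0 °C; then MeOH, rt; aq. NH4Cl
Reagents that add atoms: (trimethylsilyl)methyllithium, [Li]C[Si](C)(C)C
Why: Nucleophilic acyl substitution on the aryl lactone with phenoxide as leaving group (ester to methyl ketone conversion with Me3SiCH2Li), where the α-silyl ketone 10 is at once deprotonated by the second equivalent, which stops over-addition, and methanolysis of the C–Si bond gives the methyl ketone with the phenol freed and the stereocentre untouched.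

Step 5
Reactants: 11 (3S)-3-(2-hydroxy-4-methylphenyl)-3-methylhept-6-en-2-one; 12 4-methylbenzenesulfonohydrazide
Product: 13 N′-[(3S)-3-(2-hydroxy-4-methylphenyl)-3-methylhept-6-en-2-ylidene]-4-methylbenzenesulfonohydrazide
Conditions: TsNHNH2 (1.3 equiv), AcOH (cat.), MeOH, 60 °C; crystallise
Reagents that add atoms: 4-methylbenzenesulfonohydrazide, Cc1ccc(cc1)S(=O)(=O)NN
Why: Acid-catalysed condensation of the ketone (in equilibrium with its cyclic hemiketal) to the tosylhydrazone, which is crystallised to remove water and acid before the base step and to raise enantiomeric purity.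

Step 6
Reactants: 13 N′-[(3S)-3-(2-hydroxy-4-methylphenyl)-3-methylhept-6-en-2-ylidene]-4-methylbenzenesulfonohydrazide
Product: 16 2-[(1S,2R,5R)-1,2-dimethylbicyclo[3.1.0]hexan-2-yl]-5-methylphenol, via diazoalkane 14 (not isolated), via pyrazoline 15 (not isolated)
Conditions: NaH (2.05 equiv), PhMe, 0 to 110 °C; aq. NH4Cl wash; then hν (350 nm), PhMe, rt
Reagents that add atoms: none
Why: Aprotic Bamford–Stevens fragmentation of the sodium hydrazonide (phenol held as phenoxide so that no O–H can protonate the diazo carbon) gives diazoalkane 14, whose intramolecular 1,3-dipolar cycloaddition onto the terminal alkene closes the cyclopentane and 1-pyrazoline rings in one event, and photochemical N2 loss (1,3-diradical recombination) contracts the pyrazoline to the cyclopropane; the cis fusion is enforced, C5 is set relative to the quaternary carbon in the cycloaddition, where the aryl group is expected to sit beside the slim N=N unit instead of eclipsing the methyl on the diazo carbon and so ends cis to the future cyclopropane CH2, and C1 follows from the cis fusion.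

Step 7
Reactants: 16 2-[(1S,2R,5R)-1,2-dimethylbicyclo[3.1.0]hexan-2-yl]-5-methylphenol; 17 N-bromosuccinimide
Product: 18 2,4-dibromo-6-[(1S,2R,5R)-1,2-dimethylbicyclo[3.1.0]hexan-2-yl]-3-methylphenol
Conditions: NBS (2.05 equiv), MeCN, 0 °C to rt, dark
Reagents that add atoms: N-bromosuccinimide, O=C1CCC(=O)N1Br
Why: Electrophilic aromatic bromination directed by the phenol OH to its para position and its one free ortho position (the third ring CH is meta to OH and flanked by the quaternary carbon), using NBS so that no HBr forms and the acid-sensitive cyclopropane and all three stereocentres stay untouched.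

**Compound list**
1 | 2-bromo-5-methylphenol | Cc1ccc(Br)c(O)c1 | starting material
2 | tert-butyl propanoate | CCC(=O)OC(C)(C)C | starting material
3 | tert-butyl 2-(2-hydroxy-4-methylphenyl)propanoate (racemic) | CC(C(=O)OC(C)(C)C)c1ccc(C)cc1O | intermediate
4 | 3,6-dimethyl-1-benzofuran-2(3H)-one (racemic) | CC1C(=O)Oc2cc(C)ccc12 | intermediate
5 | acrolein (prop-2-enal) | C=CC=O | starting material
6 | 3-[(3S)-3,6-dimethyl-2-oxo-2,3-dihydro-1-benzofuran-3-yl]propanal | Cc1ccc2c(c1)OC(=O)[C@@]2(C)CCC=O | intermediate
7 | methyltriphenylphosphonium bromide | C[P+](c1ccccc1)(c1ccccc1)c1ccccc1.[Br-] | starting material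
8 | (3S)-3-(but-3-en-1-yl)-3,6-dimethyl-1-benzofuran-2(3H)-one | Cc1ccc2c(c1)OC(=O)[C@@]2(C)CCC=C | intermediate
9 | (trimethylsilyl)methyllithium | [Li]C[Si](C)(C)C | starting material
10 | (3S)-3-(2-hydroxy-4-methylphenyl)-3-methyl-1-(trimethylsilyl)hept-6-en-2-one (dilithium salt in the flask) | Cc1ccc([C@](C(=O)C[Si](C)(C)C)(C)CCC=C)c(O)c1 | intermediate
11 | (3S)-3-(2-hydroxy-4-methylphenyl)-3-methylhept-6-en-2-one | Cc1ccc([C@](C(C)=O)(C)CCC=C)c(O)c1 | intermediate
12 | 4-methylbenzenesulfonohydrazide | Cc1ccc(cc1)S(=O)(=O)NN | starting material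
13 | N′-[(3S)-3-(2-hydroxy-4-methylphenyl)-3-methylhept-6-en-2-ylidene]-4-methylbenzenesulfonohydrazide | Cc1ccc([C@](C(C)=NNS(=O)(=O)c2ccc(C)cc2)(C)CCC=C)c(O)c1 | intermediate
14 | 2-[(3S)-2-diazo-3-methylhept-6-en-3-yl]-5-methylphenol (sodium phenoxide in the flask) | Cc1ccc([C@](C(C)=[N+]=[N-])(C)CCC=C)c(O)c1 | intermediate
15 | 2-[(3aR,6S,6aS)-6,6a-dimethyl-3,3a,4,5,6,6a-hexahydrocyclopenta[c]pyrazol-6-yl]-5-methylphenol | Cc1ccc([C@]2(C)CC[C@@H]3CN=N[C@@]32C)c(O)c1 | intermediate
16 | 2-[(1S,2R,5R)-1,2-dimethylbicyclo[3.1.0]hexan-2-yl]-5-methylphenol | Cc1ccc([C@]2(C)CC[C@@H]3C[C@@]32C)c(O)c1 | intermediate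
17 | N-bromosuccinimide | O=C1CCC(=O)N1Br | starting material
18 | 2,4-dibromo-6-[(1S,2R,5R)-1,2-dimethylbicyclo[3.1.0]hexan-2-yl]-3-methylphenol | Cc1c(Br)cc([C@]2(C)CC[C@@H]3C[C@@]32C)c(O)c1Br | target

**Step count**
Total steps: 7. Longest linear sequence: 7.

**Three steps most likely to fail**

Step 6. The facial selectivity of the cycloaddition is argued from sterics, not proven, so the C1/C5 epimer of 16 may form in quantity. The carbene 1,2-hydrogen shift or cyclisation onto the phenol oxygen may also compete. The fallback sets out from 11 and comes back at 16. Ketone 11 is methylenated with Cp2TiMe2 (PhMe, 70 °C) to 2-[(3R)-2,3-dimethylhepta-1,6-dien-3-yl]-5-methylphenol F1. Ring-closing metathesis with the second-generation Grubbs catalyst (CH2Cl2, 40 °C) gives 2-[(1R)-1,2-dimethylcyclopent-2-en-1-yl]-5-methylphenol F2. Cyclopropanation with Et2Zn and CH2I2 (CH2Cl2, 0 °C to rt) is directed by the zinc phenoxide to the aryl face and gives 16.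

Step 2. The small 3-methyl group may give only moderate enantioselectivity, and acrolein can polymerise. The fallback sets out from 8 of insufficient enantiomeric purity and comes back at 8 as a single enantiomer. The aryl lactone is opened with (S)-1-phenylethylamine (THF, rt) to (2S)-2-(2-hydroxy-4-methylphenyl)-2-methyl-N-[(1S)-1-phenylethyl]hex-5-enamide F3 together with its diastereomer (2R)-2-(2-hydroxy-4-methylphenyl)-2-methyl-N-[(1S)-1-phenylethyl]hex-5-enamide F4. The two are separated by crystallisation or chromatography. F3 is relactonised with TsOH in PhMe at reflux, which releases the amine and returns 8.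

Step 1. The o-bromophenoxide may undergo oxidative addition slowly, and the ester enolate may self-condense. The fallback sets out from 1 and comes back at 4. Compound 1 is treated with n-butyllithium (2.1 equiv, THF, −78 °C; O-lithiation and Br/Li exchange) and then ethyl pyruvate to give ethyl 2-hydroxy-2-(2-hydroxy-4-methylphenyl)propanoate (racemic) F5. On work-up with TsOH this closes to 3-hydroxy-3,6-dimethyl-1-benzofuran-2(3H)-one (racemic) F6. The tertiary benzylic hydroxyl is removed with H3PO2 and catalytic I2 in AcOH at 80 °C to give 4.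

**Further compounds**
F1 | step 6 | 2-[(3R)-2,3-dimethylhepta-1,6-dien-3-yl]-5-methylphenol | Cc1ccc([C@](C(C)=C)(C)CCC=C)c(O)c1
F2 | step 6 | 2-[(1R)-1,2-dimethylcyclopent-2-en-1-yl]-5-methylphenol | Cc1ccc([C@]2(C)CCC=C2C)c(O)c1
F3 | step 2 | (2S)-2-(2-hydroxy-4-methylphenyl)-2-methyl-N-[(1S)-1-phenylethyl]hex-5-enamide | Cc1ccc([C@](C(=O)N[C@@H](C)c2ccccc2)(C)CCC=C)c(O)c1
F4 | step 2 | (2R)-2-(2-hydroxy-4-methylphenyl)-2-methyl-N-[(1S)-1-phenylethyl]hex-5-enamide | Cc1ccc([C@@](C(=O)N[C@@H](C)c2ccccc2)(C)CCC=C)c(O)c1
F5 | step 1 | ethyl 2-hydroxy-2-(2-hydroxy-4-methylphenyl)propanoate (racemic) | CCOC(=O)C(C)(O)c1ccc(C)cc1O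
F6 | step 1 | 3-hydroxy-3,6-dimethyl-1-benzofuran-2(3H)-one (racemic) | CC1(O)C(=O)Oc2cc(C)ccc12
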